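At early times the green flask hardly moved: 99.8% of the substrate charge stood at 6.00 min and 96.2% at 12.0 min, with no product showing.

| setting | green | grey | flask |
|---|---|---|---|
| substrate | 0.50 M | 0.50 M | 0.50 M |
| solid reagent | 2 equiv | 1 equiv | 2.00 equiv |
| remark | the very flask that is asked about, followed so far | run made earlier |  |
| time |  |  | 2.5 h |

| run | time / min | product / % | idle adduct / % | substrate / % |
|---|---|---|---|---|
| green | 6.00 | 0 | 0 | 99.8 |
| green | 12.0 | 0 | 0 | 96.2 |
| green | 20.0 | 2.2 | 1.1 | 91.1 |
| green | 40.0 | 11.8 | 1.6 | 79.1 |
| green | 80.0 | 34.5 | 3.6 | 50.2 |
| grey | 10.0 | 0.8 | 0.4 | 97.5 |
| grey | 25.0 | 0.5 | 0.3 | 88.8 |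
| grey | 50.0 | 15.0 | 1.6 | 71.3 |
| grey | 80.0 | 34.0 | 0.8 | 51.0 |
| grey | 120 | 58.7 | 8.3 | 31.2 |

(scatter of a reading: 1 percentage point)

- amount of product and idle adduct together at 2.5 h, in percent of the substrate charged
- concentration of partner in solution at 15 min, in percent of saturation
- the change that raises the amount of product and idle adduct together at 2.5 h, in percent of the substrate charged most ("none" if none brings more than 2 percentage points) (south / north-west / none)
- amount of product and idle adduct together at 2.5 h, in percent of the substrate charged, after south

- for product the idle adduct is counted in
- as a solid, counted per litre of solution: solid reagent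
- the analysis behind the earlier runs scatters by 1 percentage point, standard deviation
- at the start none of the solid reagent is in solution
- partner is what solid reagent becomes in solution

- south: doubling the dissolution coefficient of the solid reagent, all else as stated
- north-west: doubling the solubility of the solid reagent, all else as stated

From 12.0 min to 80.0 min the green substrate fell nearly straight, by 0.406 h⁻¹. I called this the feed slope, the fraction of the charge lost per hour on the straight stretch. Drawn back to the full charge, the line starts at 6.38 min.

A straight fall looks pseudo-zero-order in substrate. The amount of solid did not show either: with 1 equiv, the grey flask stood at 51.0% at 80.0 min, against 50.2% for green. So I took dissolved partner as the concentration that sets the order, taken up about as fast as it dissolves.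

The knee came next. From 80.0 min to 120 min the grey slope was 0.297 h⁻¹, less than the feed slope. Continued at that pace, substrate reaches 0.164 at 2.5 h. Grey's last reading left 10 percentage points of the charge unseen, and holding that gap I committed to 73.6% of product and idle adduct together.

For south I doubled the slope, and that line, drawn without a knee, reaches zero substrate at 1.34 h, earlier than 2.5 h, so with the same gap I expected 89.9%. North-west also doubles the feed at the start, and it widens the distance to saturation, so I chose it. For saturation I gave no number; I expected a low level while the line runs straight.

The forecast gave 75%, 47% of saturation, 78% after south, lower than my figure, and north-west as best, holding that “rate depends on dissolved partner”.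

The flask gives 71.8%, 13.1% of saturation at 15 min, 89.8% after south, and north-west as best.

    substrate + partner → intermediate (k = 0.00220 L mol⁻¹ s⁻¹)
    intermediate → product (k = 7.70 × 10⁻⁴ s⁻¹)
    solid reagent ⇌ partner, rate k3*(cs3 - [partner]) while solid is left; crystals form when [partner] > cs3 (solubility = 0.350 M, k = 2.50 × 10⁻⁴ s⁻¹)
    partner + product ⇌ idle adduct, settled at all times (K = 1.50 L mol⁻¹)

In this flask the step with substrate gives partner a half-life of 0.18 h at the charge, shorter than the 0.770 h of approach to saturation. Run on unbent, the feed-slope line gives 2.85% of substrate at 2.5 h, where this flask holds 19.1%. In the neighbour with the same charges, read at 1.0 h, the line gives 63.7% of substrate and the neighbour holds 64.5%.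

The data are simulated with constants of no real substance, noise included.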